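**Plan**

- Retrosynthetic cuts, in order: the three O–Si bonds; then C2–C1′ (ring C to ring B), which leads back to a flat 6-alkenylchromone and an arylboronic acid; then C6–C1″ (ring A to the chain); then C6–I.
- Forward: rings A and C are bought together as planar 5,7-dihydroxychromone. O7 is silylated, C6 is iodinated under direction of the chelated 5-OH, the C10 chain is attached by a Heck reaction, ring B is added last, and the silyl groups are removed.
- Stereochemistry: C3″ comes unchanged from the chiral pool, (S)-β-citronellene. C2 is created by ligand control in a Rh-catalysed enantioselective 1,4-arylation that dearomatises the γ-pyrone ring.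
- Enabling feature: C2 is the β-carbon of the C4 ketone inside ring C and carries both ring B and the only ring stereocentre, so it maps onto C2=C3 of a chromone. O1–C2 is never broken, so no 2′-hydroxychalcone forms; that is the species through which C2 racemises and C6/C8 substitution scrambles.
- Constraint: the o-hydroxystyrene with its remote trisubstituted olefin cyclises through an o-quinone methide under acid, hence silyl protection only and a buffered fluoride finish.

Key step: step 6

Assumptions: 5,7-dihydroxychromone (1) and (S)-β-citronellene (4) are bought as such. The (S)-configured biaryl bisphosphine is assumed to give the 2S adduct by the usual cyclic-enone model; this is to be checked on 2 before 5 is committed, and the (R)-ligand is used if the sense is opposite.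

**Route**

Step 1
Reactants: 1 5,7-dihydroxy-4H-chromen-4-one
Product: 2 5-hydroxy-7-[(triisopropylsilyl)oxy]-4H-chromen-4-one
Conditions: TIPSCl (1.05 equiv), imidazole, DMF, 0 °C
Reagents that add atoms: chlorotriisopropylsilane, CC(C)[Si](Cl)(C(C)C)C(C)C
Why: Chemoselective O-silylation, since the 7-OH is the acidic, unhindered phenol whereas the 5-OH is held in a hydrogen bond to the C4 carbonyl and stays free to direct step 2; no stereocentre is formed.

Step 2
Reactants: 2 5-hydroxy-7-[(triisopropylsilyl)oxy]-4H-chromen-4-one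
Product: 3 5-hydroxy-6-iodo-7-[(triisopropylsilyl)oxy]-4H-chromen-4-one
Conditions: NIS (1.0 equiv), DMF, 0 °C to rt, dark
Reagents that add atoms: N-iodosuccinimide, O=C1CCC(=O)N1I
Why: Electrophilic aromatic iodination directed by the free chelated 5-OH, which on 5-hydroxy-7-alkoxy chromones and flavones should send the halogen to the ortho carbon C6 rather than to C8; no stereocentre is formed.

Step 3
Reactants: 3 5-hydroxy-6-iodo-7-[(triisopropylsilyl)oxy]-4H-chromen-4-one; 4 (3S)-3,7-dimethylocta-1,6-diene [(S)-β-citronellene]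
Product: 5 5-hydroxy-6-[(1E,3S)-3,7-dimethylocta-1,6-dien-1-yl]-7-[(triisopropylsilyl)oxy]-4H-chromen-4-one
Conditions: 4 (5 equiv), Pd(OAc)2 (10 mol %), P(o-tol)3 (20 mol %), Et3N, DMF, 90 °C, sealed vessel
Reagents that add atoms: none
Why: Mizoroki–Heck reaction in which syn-carbopalladation of the terminal alkene puts the aryl group on C1″ and syn-β-hydride elimination toward the benzylic hydrogen should give the conjugated E-styrene, the trisubstituted olefin being too hindered to insert; C3″ comes unchanged from 4.

Step 4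
Reactants: 6 4-bromobenzene-1,2-diol
Product: 7 4-bromo-1,2-bis[(tert-butyldimethylsilyl)oxy]benzene
Conditions: TBSCl (2.4 equiv), imidazole, DMF, rt
Reagents that add atoms: tert-butylchlorodimethylsilane, CC(C)(C)[Si](C)(C)Cl
Why: Standard imidazole-mediated silylation of both phenols, which masks the catechol against chelation of rhodium and self-condensation with the boronic acid.

Step 5
Reactants: 7 4-bromo-1,2-bis[(tert-butyldimethylsilyl)oxy]benzene
Product: 10 {3,4-bis[(tert-butyldimethylsilyl)oxy]phenyl}boronic acid, via aryllithium 8 (not isolated), via lithium aryltriisopropoxyborate 9 (not isolated)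
Conditions: n-BuLi, THF, −78 °C; B(OiPr)3, −78 °C to rt; 1 M HCl, 0 °C, brief
Reagents that add atoms: triisopropyl borate, CC(C)OB(OC(C)C)OC(C)C; water, O; n-butyllithium, CCCC[Li] (lithium of 8 and 9 only)
Why: Bromine–lithium exchange followed by borylation with a trialkyl borate and hydrolysis; the lithium is not ortho to a silyl ether, so no silyl migration is expected.

Step 6
Reactants: 5 5-hydroxy-6-[(1E,3S)-3,7-dimethylocta-1,6-dien-1-yl]-7-[(triisopropylsilyl)oxy]-4H-chromen-4-one; 10 {3,4-bis[(tert-butyldimethylsilyl)oxy]phenyl}boronic acid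
Product: 11 (2S)-2-{3,4-bis[(tert-butyldimethylsilyl)oxy]phenyl}-6-[(1E,3S)-3,7-dimethylocta-1,6-dien-1-yl]-5-hydroxy-7-[(triisopropylsilyl)oxy]chroman-4-one
Conditions: 10 (3 equiv), [RhCl(C2H4)2]2 (2.5 mol %), (S)-MeO-F12-BIPHEP (5.5 mol %), aq. KOH (0.25 equiv), CH2Cl2–H2O, 30 °C
Reagents that add atoms: none
Why: Rh(I)-catalysed Hayashi–Miyaura 1,4-addition, a reaction type established for chromones: the aryl group passes from boron to a Rh–OH species, the aryl–rhodium adds across C2=C3 on the enantioface selected by the bisphosphine, and the oxa-π-allyl rhodium enolate is protonated by water at C3, which regenerates Rh–OH. No ring is closed; the planar γ-pyrone ring C is converted into the chromanone ring, and because O1–C2 is never broken no chalcone can form and the C6 regiochemistry cannot reopen. The only new stereocentre, C2, is set by the ligand ((S)-bisphosphine to 2S by the cyclic-enone model), and the C3″ centre is too remote to influence it. The step needs 1,4- over 1,2-addition and reaction at the enone in preference to the styrene and the trisubstituted olefin. The chelated 5-OH···O=C4 hydrogen bond activates the enone and deactivates the product ketone, arylrhodium species do not insert into unactivated alkenes under these conditions, and protonation of the enolate should be faster than β-aryloxide elimination.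

Step 7
Reactants: 11 (2S)-2-{3,4-bis[(tert-butyldimethylsilyl)oxy]phenyl}-6-[(1E,3S)-3,7-dimethylocta-1,6-dien-1-yl]-5-hydroxy-7-[(triisopropylsilyl)oxy]chroman-4-one
Product: 12 (2S)-2-(3,4-dihydroxyphenyl)-6-[(1E,3S)-3,7-dimethylocta-1,6-dien-1-yl]-5,7-dihydroxychroman-4-one
Conditions: TBAF (3.5 equiv), AcOH (3.5 equiv), THF, 0 °C to rt; pH 6 buffer work-up, chromatography on neutral support
Reagents that add atoms: none
Why: Fluoride cleavage of the three aryl silyl ethers, buffered with acetic acid so that no phenoxide builds up to open ring C by retro-oxa-Michael reaction and no strong acid is present to cyclise the o-hydroxystyrene; no stereocentre is touched.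

**Compound list**

1 | 5,7-dihydroxy-4H-chromen-4-one | O=c1ccoc2cc(O)cc(O)c12 | starting material
2 | 5-hydroxy-7-[(triisopropylsilyl)oxy]-4H-chromen-4-one | O=c1ccoc2cc(O[Si](C(C)C)(C(C)C)C(C)C)cc(O)c12 | intermediate
3 | 5-hydroxy-6-iodo-7-[(triisopropylsilyl)oxy]-4H-chromen-4-one | O=c1ccoc2cc(O[Si](C(C)C)(C(C)C)C(C)C)c(I)c(O)c12 | intermediate
4 | (3S)-3,7-dimethylocta-1,6-diene, (S)-β-citronellene | CC(C)=CCC[C@H](C)C=C | starting material
5 | 5-hydroxy-6-[(1E,3S)-3,7-dimethylocta-1,6-dien-1-yl]-7-[(triisopropylsilyl)oxy]-4H-chromen-4-one | CC(C)=CCC[C@H](C)/C=C/c1c(O[Si](C(C)C)(C(C)C)C(C)C)cc2occc(=O)c2c1O | intermediate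
6 | 4-bromobenzene-1,2-diol | Oc1ccc(Br)cc1O | starting material
7 | 4-bromo-1,2-bis[(tert-butyldimethylsilyl)oxy]benzene | CC(C)(C)[Si](C)(C)Oc1ccc(Br)cc1O[Si](C)(C)C(C)(C)C | intermediate
8 | {3,4-bis[(tert-butyldimethylsilyl)oxy]phenyl}lithium | [Li]c1ccc(O[Si](C)(C)C(C)(C)C)c(O[Si](C)(C)C(C)(C)C)c1 | intermediate (not isolated)
9 | lithium {3,4-bis[(tert-butyldimethylsilyl)oxy]phenyl}triisopropoxyborate | [Li+].CC(C)O[B-](OC(C)C)(OC(C)C)c1ccc(O[Si](C)(C)C(C)(C)C)c(O[Si](C)(C)C(C)(C)C)c1 | intermediate (not isolated)
10 | {3,4-bis[(tert-butyldimethylsilyl)oxy]phenyl}boronic acid | OB(O)c1ccc(O[Si](C)(C)C(C)(C)C)c(O[Si](C)(C)C(C)(C)C)c1 | intermediate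
11 | (2S)-2-{3,4-bis[(tert-butyldimethylsilyl)oxy]phenyl}-6-[(1E,3S)-3,7-dimethylocta-1,6-dien-1-yl]-5-hydroxy-7-[(triisopropylsilyl)oxy]chroman-4-one | CC(C)=CCC[C@H](C)/C=C/c1c(O[Si](C(C)C)(C(C)C)C(C)C)cc2c(c1O)C(=O)C[C@@H](c1ccc(O[Si](C)(C)C(C)(C)C)c(O[Si](C)(C)C(C)(C)C)c1)O2 | intermediate
12 | (2S)-2-(3,4-dihydroxyphenyl)-6-[(1E,3S)-3,7-dimethylocta-1,6-dien-1-yl]-5,7-dihydroxychroman-4-one | CC(C)=CCC[C@H](C)/C=C/c1c(O)cc2c(c1O)C(=O)C[C@@H](c1ccc(O)c(O)c1)O2 | target

**Summary**

Total step count: 7.
Longest linear sequence: 5 steps (steps 1, 2, 3, 6, 7; 1 → 2 → 3 → 5 → 11 → 12).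

**Steps most likely to fail**

Step 6. The chelating 5-hydroxy-4-keto unit or the bulky, electron-rich substrate may slow turnover at the chiral rhodium centre, so that a less selective background pathway erodes enantioface selection, or the arylrhodium may add 1,2 to the product ketone. The fallback replaces asymmetric C–C bond formation by a kinetic resolution. It sets out from 5, which is arylated with 10 under ligand-free [Rh(OH)(cod)]2 conditions (dioxane–H2O, rt) to give the C2-epimeric mixture of the silylated flavanone F1. Asymmetric transfer hydrogenation (Cp*Rh(III)–TsDPEN, HCO2H/Et3N, with the catalyst antipode that reduces the 2R ketone) should then convert the (2R)-epimer into the cis-(2R,4R)-flavan-4-ol F2. F2 is separated from the unreduced (2S)-ketone, which is 11, where the route is rejoined.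

Step 3. β-Hydride elimination of the alkylpalladium intermediate may go toward C3″ instead of the benzylic position, giving the non-conjugated trisubstituted alkene and, through Pd–H re-insertion, endangering C3″; insertion may also be slow because the arylpalladium is flanked by two oxygen substituents. The fallback joins arene and chain by Suzuki–Miyaura coupling with a preformed E-alkenylboron compound. It sets out from 4, which is converted by a palladium-catalysed boryl-Heck reaction (catBCl, Pd2(dba)3, bulky monophosphine, Cy2NMe, then pinacol) into the (E)-alkenyl pinacol boronate F3. Its isomeric purity is checked before use. Coupling of F3 with 3 (Pd(dppf)Cl2, K3PO4, THF–H2O, 50 °C) should give 5, where the route is rejoined.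

Step 2. The electrophile may attack C8, para to the 5-OH, or iodinate twice, especially if the bulky 7-O-silyl group shields C6. The fallback places a carbon–oxygen handle by phenoxide-directed formylation instead of a halogen by undirected substitution. It sets out from 2, which is formylated only ortho to the free 5-OH by the magnesium-mediated method (MgCl2, Et3N, paraformaldehyde, MeCN, 70 °C) to give the 6-carbaldehyde F4. Dakin-type oxidation (mCPBA, CH2Cl2; then NaHCO3, MeOH) should give the 5,6-diol F5. The non-chelated 6-OH is triflated (Tf2O, pyridine, −78 °C) to the 6-triflate F6. Heck coupling of F6 with 4 (Pd(OAc)2, dppf, LiCl, Et3N, DMF, 90 °C) should give 5, where the route is rejoined.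

**Further compounds**

F1 | step 6 | 2-{3,4-bis[(tert-butyldimethylsilyl)oxy]phenyl}-6-[(1E,3S)-3,7-dimethylocta-1,6-dien-1-yl]-5-hydroxy-7-[(triisopropylsilyl)oxy]chroman-4-one, mixture of C2 epimers | CC(C)=CCC[C@H](C)/C=C/c1c(O[Si](C(C)C)(C(C)C)C(C)C)cc2c(c1O)C(=O)CC(c1ccc(O[Si](C)(C)C(C)(C)C)c(O[Si](C)(C)C(C)(C)C)c1)O2
F2 | step 6 | (2R,4R)-2-{3,4-bis[(tert-butyldimethylsilyl)oxy]phenyl}-6-[(1E,3S)-3,7-dimethylocta-1,6-dien-1-yl]-7-[(triisopropylsilyl)oxy]chromane-4,5-diol | CC(C)=CCC[C@H](C)/C=C/c1c(O[Si](C(C)C)(C(C)C)C(C)C)cc2c(c1O)[C@H](O)C[C@H](c1ccc(O[Si](C)(C)C(C)(C)C)c(O[Si](C)(C)C(C)(C)C)c1)O2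
F3 | step 3 | 2-[(1E,3S)-3,7-dimethylocta-1,6-dien-1-yl]-4,4,5,5-tetramethyl-1,3,2-dioxaborolane | CC(C)=CCC[C@H](C)/C=C/B1OC(C)(C)C(C)(C)O1
F4 | step 2 | 5-hydroxy-4-oxo-7-[(triisopropylsilyl)oxy]-4H-chromene-6-carbaldehyde | O=Cc1c(O[Si](C(C)C)(C(C)C)C(C)C)cc2occc(=O)c2c1O
F5 | step 2 | 5,6-dihydroxy-7-[(triisopropylsilyl)oxy]-4H-chromen-4-one | Oc1c(O[Si](C(C)C)(C(C)C)C(C)C)cc2occc(=O)c2c1O
F6 | step 2 | 5-hydroxy-4-oxo-7-[(triisopropylsilyl)oxy]-4H-chromen-6-yl trifluoromethanesulfonate | O=S(=O)(Oc1c(O[Si](C(C)C)(C(C)C)C(C)C)cc2occc(=O)c2c1O)C(F)(F)F
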